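## Retrosynthetic overview

1. The central dihydropyran (ring D) of the target is cut by a retro-hetero-Diels–Alder across C3–C1' and C4–O. Both halves trace back to 4-hydroxy-1-methylquinolin-2(1H)-one (1).
2. Dienophile half: 1 + prenal (2) → prenylidene quinone methide (3) → oxa-6π → N-methylflindersine (4). The dimethylpyran (ring C) is formed first.
3. Heterodiene half: 3-methylbutane-1,3-diol (5) → 3-hydroxy-3-methylbutanal (6). Then 6 + 1 → an already hydrated quinone methide (7), so no late alkene hydration is needed.
4. Ring D is formed last. 7 + 4 react exo under a chiral phosphoric acid that grips the free tertiary OH and the lactam C=O of 7, giving the target (8) with all three stereocentres set in one step.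

**Locants.** C3 and C4 are the two sp3 CH of ring C; C3 is next to CMe2 and C4 bears O. C1' is the CH carrying CH2C(CH3)2OH. The target SMILES reads as (3R,4S,1'R), with H-3/H-4 cis and H-3/H-1' trans (side chain trans to CMe2).

**Assumption.** The sense of induction of the new catalytic step cannot be derived from precedent. The route is written with the (R)-configured acid. If chiral HPLC plus ECD or X-ray of 8 shows the mirror image, the equally available (S)-acid is used and nothing else changes.

## Route

Step 1
Reactants: 1 4-hydroxy-1-methylquinolin-2(1H)-one; 2 3-methylbut-2-enal (prenal, 1.5 equiv)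
Product: 4 N-methylflindersine, via prenylidene quinolinedione 3 (not isolated)
Conditions: ethylenediammonium diacetate (EDDA, 10 mol %), CH2Cl2, reflux, 8 h
Reagents that add atoms: none
Why: Knoevenagel condensation gives the (E)-dienone quinone methide 3, which closes at once by oxa-6π electrocyclisation (formal [3+3]) to the 2H-pyran; no stereocentre is formed.

Step 2
Reactants: 5 3-methylbutane-1,3-diol
Product: 6 3-hydroxy-3-methylbutanal
Conditions: 2,2,6,6-tetramethylpiperidine-1-oxyl (TEMPO, 5 mol %), PhI(OAc)2 (1.05 equiv), CH2Cl2, 0 °C to rt, 3 h; short SiO2 plug (pentane, then Et2O), cold concentration, used at once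
Reagents that add atoms: none
Why: The oxoammonium (TEMPO/diacetoxyiodobenzene) oxidation touches only the primary carbinol because the tertiary one has no α-H, stops at the aldehyde without water, and is mild enough to avoid β-elimination to prenal; no stereocentre is formed.

Step 3
Reactants: 1 4-hydroxy-1-methylquinolin-2(1H)-one; 6 3-hydroxy-3-methylbutanal; 4 N-methylflindersine
Product: 8 target CNP0202276.1 [(3R,4S,1'R)-hexacyclic bis(pyranoquinolinone) tertiary alcohol], via hydroxybutylidene quinolinedione 7 (not isolated)
Conditions: (R)-3,3'-bis(2,4,6-triisopropylphenyl)-1,1'-binaphthyl-2,2'-diyl hydrogen phosphate ((R)-TRIP, 10 mol %), 4 (2 equiv), 6 (1.3 equiv), 1 (1 equiv, solid, in portions over 24 h), 5 Å MS, toluene (0.5 M), 35 °C, 72 h; chromatography (excess 4 recovered), recrystallisation to raise ee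
Reagents that add atoms: none
Why: Proposed new method: a catalytic enantioselective three-component Knoevenagel/inverse-demand hetero-Diels–Alder domino reaction; 1 and 6 condense under the acid to the doubly activated oxadiene (Z)-7, whose lactam C2=O accepts the P–OH hydrogen bond while its tertiary O–H donates to P=O, so the side chain is held syn to C2=O ("outside" on the O=C4–C3=C1' diene), the LUMO is lowered and one triisopropylphenyl wing covers the Re face of C1'; the nucleophilic dienol-ether terminus C3 of 4 (3Re,4Si face) bonds to the Si face of C1' and O4 closes on the developing C4 cation, which fixes the regiochemistry; suprafacial addition to the ring Z-alkene makes H-3/H-4 cis, and the exo approach forced by the pseudo-axial methyl of CMe2 puts the side chain trans to CMe2, giving (3R,4S,1'R); the weak acid leaves the tertiary alcohol and the new benzylic C4–O bond intact, the low solubility and slow dosing of 1 hold back its Michael addition to 7, and loss of water from 6 or 7 only gives 2 or 3 and hence more 4; the closest known reaction types are the achiral Tietze domino Knoevenagel/hetero-Diels–Alder reaction of 4-hydroxyquinolones and 4-hydroxycoumarins and the chiral-phosphoric-acid-catalysed [4+2] cycloadditions of in situ generated ortho-quinone methides with styrene-type alkenes.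

## Compound list

1 | 4-hydroxy-1-methylquinolin-2(1H)-one | Cn1c(=O)cc(O)c2ccccc21 | starting material
2 | 3-methylbut-2-enal (prenal) | CC(C)=CC=O | starting material
3 | (E)-1-methyl-3-(3-methylbut-2-en-1-ylidene)quinoline-2,4(1H,3H)-dione (chain syn to C4=O) | CN1C(=O)/C(=C/C=C(C)C)C(=O)c2ccccc21 | intermediate
4 | N-methylflindersine (2,2,6-trimethyl-2,6-dihydro-5H-pyrano[3,2-c]quinolin-5-one) | Cn1c(=O)c2c(c3ccccc31)OC(C)(C)C=C2 | intermediate
5 | 3-methylbutane-1,3-diol | CC(C)(O)CCO | starting material
6 | 3-hydroxy-3-methylbutanal | CC(C)(O)CC=O | intermediate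
7 | (Z)-3-(3-hydroxy-3-methylbutylidene)-1-methylquinoline-2,4(1H,3H)-dione (chain syn to C2=O) | CN1C(=O)/C(=C\CC(C)(C)O)C(=O)c2ccccc21 | intermediate
8 | CNP0202276.1: N-methylflindersine unit whose pyran C3–C4 bond is cis-fused to a second dihydropyrano[3,2-c]quinolin-5-one (C4–O, C3–C1'), C1' bearing CH2C(CH3)2OH; (3R,4S,1'R), H-3/H-4 cis, H-3/H-1' trans | Cn1c(=O)c2c(c3ccccc31)OC(C)(C)[C@H]1[C@@H]2Oc2c(c(=O)n(C)c3ccccc23)[C@@H]1CC(C)(C)O | target

## Step count and risks

Total steps: 3. Longest linear sequence: 2 (1 → 4 → 8, or equally 5 → 6 → 8).

**Step 3 is the most likely to fail.** Three things can go wrong: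
- Free 1 may add to 7 faster than 4 does.
- 7 may tautomerise and lose water.
- The level and sense of enantiocontrol are unproven.

The fallback sets out from 1 and 6, uses 4, and comes back at 8.
- Two equivalents of 1 are condensed on purpose with 6 (EtOH, 60 °C). This gives the crystalline bis-adduct 3,3'-(3-hydroxy-3-methylbutane-1,1-diyl)bis(4-hydroxy-1-methylquinolin-2(1H)-one) F1, a storable reservoir of the heterodiene.
- F1 is heated with 4 (3 equiv) and ethylenediammonium diacetate in 1,4-dioxane at 100 °C. Retro-Michael cleavage releases 7 slowly together with 1, which is recovered.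
- The purely substrate-controlled exo hetero-Diels–Alder reaction gives 8 as a racemate with its mirror image ent-8 F2.
- Preparative SFC on an amylose tris(3,5-dimethylphenylcarbamate) phase delivers 8. The absolute configuration then comes from resolution instead of from a catalyst.

**Step 2 is second.** Compound 6 is volatile and water-soluble, and it tends to eliminate to 2 or to oligomerise during isolation. The fallback sets out from 5 and comes back at 6.
- 5 is persilylated (Me3SiCl, imidazole, CH2Cl2) to 2-methyl-2,4-bis(trimethylsilyloxy)butane F3.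
- Swern conditions ((COCl)2, DMSO, Et3N, CH2Cl2, −78 to −30 °C) attack only the unhindered primary silyl ether. They give directly the distillable and storable 3-methyl-3-(trimethylsilyloxy)butanal F4, which cannot eliminate.
- Methanolysis (MeOH, 1 mol % (R)-TRIP, 0 °C) and evaporation just before step 3 frees 6 without any aqueous work-up.

**Step 1 is the least risky.** Prenal may polymerise, or 1 may add to 3. The fallback sets out from 1 and comes back at 3 in the flask, and so at 4.
- O-alkylation of 1 with 3-chloro-3-methylbut-1-yne (K2CO3, KI, acetone, reflux) gives 1-methyl-4-[(2-methylbut-3-yn-2-yl)oxy]quinolin-2(1H)-one F5.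
- Heating in N,N-diethylaniline at 180 °C triggers a propargyl Claisen [3,3] shift to 4-hydroxy-1-methyl-3-(3-methylbuta-1,2-dien-1-yl)quinolin-2(1H)-one F6.
- A 1,5-H shift in F6 gives 3, and oxa-6π closure gives 4.

## Further compounds

F1 | step 3 | 3,3'-(3-hydroxy-3-methylbutane-1,1-diyl)bis(4-hydroxy-1-methylquinolin-2(1H)-one) | Cn1c(=O)c(C(CC(C)(C)O)c2c(O)c3ccccc3n(C)c2=O)c(O)c2ccccc21
F2 | step 3 | ent-8, the (3S,4R,1'S) mirror image of the target | Cn1c(=O)c2c(c3ccccc31)OC(C)(C)[C@@H]1[C@H]2Oc2c(c(=O)n(C)c3ccccc23)[C@H]1CC(C)(C)O
F3 | step 2 | 2-methyl-2,4-bis(trimethylsilyloxy)butane | C[Si](C)(C)OCCC(C)(C)O[Si](C)(C)C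
F4 | step 2 | 3-methyl-3-(trimethylsilyloxy)butanal | C[Si](C)(C)OC(C)(C)CC=O
F5 | step 1 | 1-methyl-4-[(2-methylbut-3-yn-2-yl)oxy]quinolin-2(1H)-one | Cn1c(=O)cc(OC(C)(C)C#C)c2ccccc21
F6 | step 1 | 4-hydroxy-1-methyl-3-(3-methylbuta-1,2-dien-1-yl)quinolin-2(1H)-one | Cn1c(=O)c(C=C=C(C)C)c(O)c2ccccc21
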